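The route rests on cutting ring C of the top unit T (O1, C2, C3, C4, C4a, C8a), a 2-aryl-3-oxy-4-arylchroman, into an ortho-quinone methide (O1=C8a–C4a=C4) and a (Z)-styrenyl C2=C3 unit. In one operation the key step forms the interflavan bond C4(T)–C6(M), C3–C4 and O1–C2, closes ring C and sets C2, C3 and C4. Its precursor is the fully benzylated epicatechin-(4β→6)-epicatechin (units M and B, made by bromine-capped cationic coupling) magnesiated at C6 of unit M through an iodide, which meets an O-Boc salicylaldehyde and a (Z)-styryl pivalate. Ester cleavage and hydrogenolysis finish the synthesis.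

Key step: step 11

Remarks on the chemistry (assumptions):
- Flavan numbering is used; the units are T (top), M (middle) and B (bottom). All C2 and C3 centres are R as in (−)-epicatechin; "4β" means the C4 aryl is trans to the C3 oxygen and to the C2 aryl.
- NBS brominates benzylated epicatechin at C8, not C6. C8 of units M and B therefore carries a bromine cap (a spectator through the key step, removed in step 13), and the C6 handle on unit M is an iodide. Exchange with i-PrMgCl·LiCl then gives the arylmagnesium chloride (LiCl complex).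
- Reagents are given by name and SMILES under each step and carry no number.

Step 1
Reactants: 1 (−)-epicatechin
Product: 2 5,7,3′,4′-tetra-O-benzylepicatechin
Conditions: BnBr (4.4 equiv), K2CO3, DMF, 0 °C to rt, Ar
Reagents that add atoms: benzyl bromide, BrCc1ccccc1
Why: Williamson etherification in which carbonate deprotonates only the four phenols and not the C3 alcohol, so C2 and C3 should stay untouched under these mild, oxygen-free conditions.

Step 2
Reactants: 2 5,7,3′,4′-tetra-O-benzylepicatechin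
Product: 3 8-bromo-5,7,3′,4′-tetra-O-benzylepicatechin
Conditions: NBS (1.0 equiv), CH2Cl2, −40 °C to rt
Reagents that add atoms: N-bromosuccinimide, O=C1CCC(=O)N1Br
Why: Electrophilic aromatic bromination, which should go to C8 (between O1 and one benzyloxy group) because it is more accessible than C6 (between two benzyloxy groups).

Step 3
Reactants: 3 8-bromo-5,7,3′,4′-tetra-O-benzylepicatechin
Product: 4 8-bromo-4β-(2-ethoxyethoxy)-5,7,3′,4′-tetra-O-benzylepicatechin
Conditions: DDQ (2 equiv), 2-ethoxyethanol (5 equiv), CH2Cl2, rt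
Reagents that add atoms: 2-ethoxyethanol, CCOCCO
Why: DDQ benzylic oxidation by hydride abstraction at C4 gives a cation stabilised by the 5,7-dioxygenated ring, and the alcohol should add anti to the C3 hydroxyl to give the 4β ether (this centre is ionised again in step 4).

Step 4
Reactants: 4 8-bromo-4β-(2-ethoxyethoxy)-5,7,3′,4′-tetra-O-benzylepicatechin; 3 8-bromo-5,7,3′,4′-tetra-O-benzylepicatechin (3 equiv, excess recovered)
Product: 5 bromine-capped dimer diol
Conditions: TMSOTf (0.5 equiv), CH2Cl2, −78 to −20 °C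
Reagents that add atoms: none
Why: Lewis-acid-promoted Friedel–Crafts alkylation by the flavan-4-yl cation, in which the C8 bromine of 3 leaves C6 as the only nucleophilic carbon, attack anti to the C2 aryl and C3 hydroxyl sets C4(M) as 4β, and the excess of 3 should keep the free C6 of 4 and of 5 from competing.

Step 5
Reactants: 5 bromine-capped dimer diol
Product: 6 bromine-capped dimer bis(3-O-benzyl ether)
Conditions: NaH, BnBr, Bu4NI (cat.), THF/DMF, 0 °C to rt
Reagents that add atoms: benzyl bromide, BrCc1ccccc1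
Why: Williamson etherification of the two secondary alkoxides removes the acidic protons before the organometallic step and touches no stereocentre.

Step 6
Reactants: 6 bromine-capped dimer bis(3-O-benzyl ether)
Product: 7 C6(M) iodide of the benzylated dimer
Conditions: NIS (1.1 equiv), CH2Cl2/MeCN, 0 °C to rt, dark
Reagents that add atoms: N-iodosuccinimide, O=C1CCC(=O)N1I
Why: Electrophilic aromatic iodination, which should be selective because C6 of unit M is the only unsubstituted carbon of a phloroglucinol ring in 6 and is far more nucleophilic than the catechol rings under acid-free conditions.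

Step 7
Reactants: 8 2,4,6-trihydroxybenzaldehyde
Product: 9 4,6-bis(benzyloxy)-2-hydroxybenzaldehyde
Conditions: BnBr (2.1 equiv), K2CO3 (2.2 equiv), DMF, 0 °C to rt
Reagents that add atoms: benzyl bromide, BrCc1ccccc1
Why: Williamson etherification in which the para hydroxyl and one ortho hydroxyl are alkylated while the remaining ortho hydroxyl, hydrogen-bonded to the formyl group, should stay free.

Step 8
Reactants: 9 4,6-bis(benzyloxy)-2-hydroxybenzaldehyde
Product: 10 2-(tert-butoxycarbonyloxy)-4,6-bis(benzyloxy)benzaldehyde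
Conditions: Boc2O, i-Pr2NEt, DMAP (cat.), THF, rt
Reagents that add atoms: di-tert-butyl dicarbonate, CC(C)(C)OC(=O)OC(=O)OC(C)(C)C
Why: DMAP-catalysed O-acylation of the phenol should give the aryl tert-butyl carbonate.

Step 9
Reactants: 11 3,4-bis(benzyloxy)benzaldehyde
Product: 12 4-ethynyl-1,2-bis(benzyloxy)benzene
Conditions: dimethyl (1-diazo-2-oxopropyl)phosphonate, K2CO3, MeOH/THF, rt
Reagents that add atoms: dimethyl (1-diazo-2-oxopropyl)phosphonate, COP(=O)(OC)C(=[N+]=[N-])C(C)=O
Why: Seyferth–Gilbert homologation in the Ohira–Bestmann variant, in which the diazomethylphosphonate anion made in the flask converts the aldehyde into the terminal alkyne through a vinylidene carbene 1,2-shift.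

Step 10
Reactants: 12 4-ethynyl-1,2-bis(benzyloxy)benzene
Product: 13 (Z)-2-[3,4-bis(benzyloxy)phenyl]ethenyl pivalate
Conditions: t-BuCO2H (1.2 equiv), Ru(η3-CH2CMeCH2)2(Ph2P(CH2)4PPh2) (2 mol %), toluene, 65 °C
Reagents that add atoms: pivalic acid, CC(C)(C)C(=O)O
Why: Ruthenium-catalysed anti-Markovnikov hydro-acyloxylation of a terminal alkyne, in which carboxylate adds to the α-carbon of a ruthenium vinylidene and protonolysis gives the trans-addition product, the (Z)-enol ester.

Step 11
Reactants: 7 C6(M) iodide of the benzylated dimer; 10 2-(tert-butoxycarbonyloxy)-4,6-bis(benzyloxy)benzaldehyde (1.2 equiv); 13 (Z)-2-[3,4-bis(benzyloxy)phenyl]ethenyl pivalate (3 equiv)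
Product: 18 benzylated bromine-capped trimer C3(T) pivalate, via arylmagnesium chloride 14 (not isolated), via magnesium alkoxide adduct 15 (not isolated), via benzylic tert-butyl carbonate phenoxide 16 (not isolated), via ortho-quinone methide 17 (not isolated)
Conditions: i-PrMgCl·LiCl (1.0 equiv), THF, −20 to 0 °C; add to 10, THF, −78 °C; then 13, −78 °C to rt; H2O quench
Reagents that add atoms: none
Why: Iodine–magnesium exchange at C6 of 7 (C–I reacts far faster than the two C–Br bonds) gives 14, which adds to the formyl group of 10; alkoxide 15 takes the Boc group from the neighbouring phenol oxygen (16), and 1,4-elimination of tert-butyl carbonate on warming releases 17, the known aryl Grignard/O-Boc salicylaldehyde entry to ortho-quinone methides with inverse-demand hetero-Diels–Alder trapping. Ring C of unit T then closes by [4+2] cycloaddition of the oxadiene O1=C8a–C4a=C4 with the C2=C3 alkene of 13; the 3,4-dialkoxyphenyl group stabilises positive charge at C2 better than the acyloxy group does at C3, so C3 should bond to the methide carbon and C2 to oxygen. C2 and C3 should come out cis because both bonds form on one face of the Z alkene. C4 should come out trans to C3 because the peri C5 benzyloxy group turns the bulky C4 aryl to the carbonyl side of the methide (Z isomer), and endo addition to that isomer places the pivalate and the C2 aryl anti to it (the E isomer would have to react exo for the same result). The absolute sense at C2, C3 and C4 depends on which methide face reacts; the only control is the chiral unit M, whose C4 aryl and geared C5/C7 benzyloxy groups shield one face of the methide, so this is the selectivity at risk, and the ring-C diastereomers should be separable because units M and B make them diastereomeric. Chemoselectivity for the aldehyde over the pivalate is secured by adding 13 only after the Grignard reagent has been consumed at −78 °C.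

Step 12
Reactants: 18 benzylated bromine-capped trimer C3(T) pivalate
Product: 19 benzylated bromine-capped trimer C3(T) alcohol
Conditions: i-Bu2AlH (4 equiv), CH2Cl2, −78 to 0 °C; KNaC4H4O6 (aq) work-up
Reagents that add atoms: none
Why: Reductive cleavage of the hindered ester by hydride should free the C3 alcohol without base and leave benzyl ethers, aryl bromides and all stereocentres untouched.

Step 13
Reactants: 19 benzylated bromine-capped trimer C3(T) alcohol
Product: 20 epicatechin-(4β→6)-epicatechin-(4β→6)-epicatechin (target)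
Conditions: H2 (1 atm), Pd(OH)2/C, Et3N (2.2 equiv), THF/MeOH/H2O, rt
Reagents that add atoms: none
Why: Palladium-catalysed hydrogenolysis should cleave the fourteen benzyl ethers and hydrodehalogenate both aryl bromides, with triethylamine taking up HBr to protect the acid-labile interflavan bonds, and no stereocentre is affected.

Compound list

1 | (−)-epicatechin, (2R,3R)-2-(3,4-dihydroxyphenyl)chroman-3,5,7-triol | O[C@@H]1Cc2c(O)cc(O)cc2O[C@@H]1c1ccc(O)c(O)c1 | starting material

2 | 5,7,3′,4′-tetra-O-benzylepicatechin, (2R,3R)-5,7-bis(benzyloxy)-2-[3,4-bis(benzyloxy)phenyl]chroman-3-ol | c1c(OCc3ccccc3)cc2c(c1OCc3ccccc3)C[C@@H](O)[C@@H](c4ccc(OCc3ccccc3)c(OCc3ccccc3)c4)O2 | intermediate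

3 | 8-bromo-5,7,3′,4′-tetra-O-benzylepicatechin (2R,3R) | c1c(OCc3ccccc3)c(Br)c2c(c1OCc3ccccc3)C[C@@H](O)[C@@H](c4ccc(OCc3ccccc3)c(OCc3ccccc3)c4)O2 | intermediate

4 | 8-bromo-4β-(2-ethoxyethoxy)-5,7,3′,4′-tetra-O-benzylepicatechin (2R,3R; C4 ether trans to the C3 hydroxyl) | c1c(OCc3ccccc3)c(Br)c2c(c1OCc3ccccc3)[C@H](OCCOCC)[C@@H](O)[C@@H](c4ccc(OCc3ccccc3)c(OCc3ccccc3)c4)O2 | intermediate

5 | bromine-capped dimer diol, [8-bromo-5,7,3′,4′-tetra-O-benzylepicatechin]-(4β→6)-[8-bromo-5,7,3′,4′-tetra-O-benzylepicatechin] | c1c(OCc3ccccc3)c(Br)c2c(c1OCc3ccccc3)[C@H](c5c(OCc3ccccc3)c(Br)c6c(c5OCc3ccccc3)C[C@@H](O)[C@@H](c7ccc(OCc3ccccc3)c(OCc3ccccc3)c7)O6)[C@@H](O)[C@@H](c4ccc(OCc3ccccc3)c(OCc3ccccc3)c4)O2 | intermediate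

6 | bromine-capped dimer bis(3-O-benzyl ether), [8-bromo-penta-O-benzylepicatechin]-(4β→6)-[8-bromo-penta-O-benzylepicatechin] | c1c(OCc3ccccc3)c(Br)c2c(c1OCc3ccccc3)[C@H](c5c(OCc3ccccc3)c(Br)c6c(c5OCc3ccccc3)C[C@@H](OCc3ccccc3)[C@@H](c7ccc(OCc3ccccc3)c(OCc3ccccc3)c7)O6)[C@@H](OCc3ccccc3)[C@@H](c4ccc(OCc3ccccc3)c(OCc3ccccc3)c4)O2 | intermediate

7 | C6(M) iodide of the benzylated dimer, [8-bromo-6-iodo-penta-O-benzylepicatechin]-(4β→6)-[8-bromo-penta-O-benzylepicatechin] | Ic1c(OCc3ccccc3)c(Br)c2c(c1OCc3ccccc3)[C@H](c5c(OCc3ccccc3)c(Br)c6c(c5OCc3ccccc3)C[C@@H](OCc3ccccc3)[C@@H](c7ccc(OCc3ccccc3)c(OCc3ccccc3)c7)O6)[C@@H](OCc3ccccc3)[C@@H](c4ccc(OCc3ccccc3)c(OCc3ccccc3)c4)O2 | intermediate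

8 | 2,4,6-trihydroxybenzaldehyde | O=Cc1c(O)cc(O)cc1O | starting material

9 | 4,6-bis(benzyloxy)-2-hydroxybenzaldehyde | O=Cc1c(O)cc(OCc2ccccc2)cc1OCc1ccccc1 | intermediate

10 | 2-(tert-butoxycarbonyloxy)-4,6-bis(benzyloxy)benzaldehyde | O=Cc1c(OC(=O)OC(C)(C)C)cc(OCc2ccccc2)cc1OCc1ccccc1 | intermediate

11 | 3,4-bis(benzyloxy)benzaldehyde | O=Cc1ccc(OCc2ccccc2)c(OCc2ccccc2)c1 | starting material

12 | 4-ethynyl-1,2-bis(benzyloxy)benzene | C#Cc1ccc(OCc2ccccc2)c(OCc2ccccc2)c1 | intermediate

13 | (Z)-2-[3,4-bis(benzyloxy)phenyl]ethenyl pivalate | CC(C)(C)C(=O)O/C=C\c1ccc(OCc2ccccc2)c(OCc2ccccc2)c1 | intermediate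

14 | C6(M) arylmagnesium chloride of the benzylated bromine-capped dimer (LiCl complex) | Cl[Mg]c1c(OCc3ccccc3)c(Br)c2c(c1OCc3ccccc3)[C@H](c5c(OCc3ccccc3)c(Br)c6c(c5OCc3ccccc3)C[C@@H](OCc3ccccc3)[C@@H](c7ccc(OCc3ccccc3)c(OCc3ccccc3)c7)O6)[C@@H](OCc3ccccc3)[C@@H](c4ccc(OCc3ccccc3)c(OCc3ccccc3)c4)O2.[Li+].[Cl-] | intermediate

15 | chloromagnesium alkoxide of the diarylmethanol from 14 and 10, Boc still on the phenol oxygen (both carbinol epimers) | Cl[Mg]OC(c8c(OC(=O)OC(C)(C)C)cc(OCc3ccccc3)cc8OCc3ccccc3)c1c(OCc3ccccc3)c(Br)c2c(c1OCc3ccccc3)[C@H](c5c(OCc3ccccc3)c(Br)c6c(c5OCc3ccccc3)C[C@@H](OCc3ccccc3)[C@@H](c7ccc(OCc3ccccc3)c(OCc3ccccc3)c7)O6)[C@@H](OCc3ccccc3)[C@@H](c4ccc(OCc3ccccc3)c(OCc3ccccc3)c4)O2 | intermediate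

16 | benzylic tert-butyl carbonate with chloromagnesium phenoxide (after Boc transfer; both carbinol epimers) | CC(C)(C)OC(=O)OC(c8c(O[Mg]Cl)cc(OCc3ccccc3)cc8OCc3ccccc3)c1c(OCc3ccccc3)c(Br)c2c(c1OCc3ccccc3)[C@H](c5c(OCc3ccccc3)c(Br)c6c(c5OCc3ccccc3)C[C@@H](OCc3ccccc3)[C@@H](c7ccc(OCc3ccccc3)c(OCc3ccccc3)c7)O6)[C@@H](OCc3ccccc3)[C@@H](c4ccc(OCc3ccccc3)c(OCc3ccccc3)c4)O2 | intermediate

17 | ortho-quinone methide of unit T, 3,5-bis(benzyloxy)-6-(arylmethylidene)cyclohexa-2,4-dienone with the dimer C6(M) aryl on the methide carbon, Z (aryl on the carbonyl side) | O=C1C=C(OCc3ccccc3)C=C(OCc3ccccc3)/C1=C/c1c(OCc3ccccc3)c(Br)c2c(c1OCc3ccccc3)[C@H](c5c(OCc3ccccc3)c(Br)c6c(c5OCc3ccccc3)C[C@@H](OCc3ccccc3)[C@@H](c7ccc(OCc3ccccc3)c(OCc3ccccc3)c7)O6)[C@@H](OCc3ccccc3)[C@@H](c4ccc(OCc3ccccc3)c(OCc3ccccc3)c4)O2 | intermediate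

18 | benzylated bromine-capped trimer C3(T) pivalate, [5,7,3′,4′-tetra-O-benzyl-3-O-pivaloylepicatechin]-(4β→6)-[8-bromo-penta-O-benzylepicatechin]-(4β→6)-[8-bromo-penta-O-benzylepicatechin] | C(c3ccccc3)Oc1cc(OCc3ccccc3)c2c(c1)O[C@H](c4ccc(OCc3ccccc3)c(OCc3ccccc3)c4)[C@H](OC(=O)C(C)(C)C)[C@H]2c1c(OCc3ccccc3)c(Br)c2c(c1OCc3ccccc3)[C@H](c5c(OCc3ccccc3)c(Br)c6c(c5OCc3ccccc3)C[C@@H](OCc3ccccc3)[C@@H](c7ccc(OCc3ccccc3)c(OCc3ccccc3)c7)O6)[C@@H](OCc3ccccc3)[C@@H](c4ccc(OCc3ccccc3)c(OCc3ccccc3)c4)O2 | intermediate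

19 | benzylated bromine-capped trimer C3(T) alcohol | C(c3ccccc3)Oc1cc(OCc3ccccc3)c2c(c1)O[C@H](c4ccc(OCc3ccccc3)c(OCc3ccccc3)c4)[C@H](O)[C@H]2c1c(OCc3ccccc3)c(Br)c2c(c1OCc3ccccc3)[C@H](c5c(OCc3ccccc3)c(Br)c6c(c5OCc3ccccc3)C[C@@H](OCc3ccccc3)[C@@H](c7ccc(OCc3ccccc3)c(OCc3ccccc3)c7)O6)[C@@H](OCc3ccccc3)[C@@H](c4ccc(OCc3ccccc3)c(OCc3ccccc3)c4)O2 | intermediate

20 | epicatechin-(4β→6)-epicatechin-(4β→6)-epicatechin, CNP0163146.2 | Oc1cc(O)c2c(c1)O[C@H](c1ccc(O)c(O)c1)[C@H](O)[C@H]2c1c(O)cc2c(c1O)[C@H](c1c(O)cc3c(c1O)C[C@@H](O)[C@@H](c1ccc(O)c(O)c1)O3)[C@@H](O)[C@@H](c1ccc(O)c(O)c1)O2 | target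

Total step count: 13. Longest linear sequence: 9 steps (steps 1, 2, 3, 4, 5, 6, 11, 12, 13).

Steps most likely to fail

1. Step 11. Addition of the doubly ortho-substituted Grignard reagent to the doubly ortho-substituted aldehyde may stall. The cycloaddition may also show poor facial selectivity on the methide, or turn stepwise and lose the 2,3-cis relationship. The fallback sets out from 4 and 5 and uses the cationic coupling of step 4 a second time. Ionisation of 4 with TMSOTf in CH2Cl2 at −78 to −20 °C in the presence of excess 5, whose only unsubstituted phloroglucinol carbon is C6 of unit M, should give the tribromo dodeca-O-benzyl trimer triol F1. All three flavan units then come from epicatechin, and the new C4(T) centre is set 4β by anti attack. F1 comes back to the route at 20 under the conditions of step 13 (H2, Pd(OH)2/C, Et3N), which remove twelve benzyl groups and three bromines.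

2. Step 4. Attack of the bromine-deactivated, doubly flanked C6 of 3 may be slow. The cation from 4 could then be captured by the free C6 of a second molecule of 4 or of product 5, which leads to oligomers. The fallback sets out from 4 and occupies both ring-A positions of the electrophile before coupling. NIS iodination at C6 should give the 6-iodo-8-bromo electrophile F2, which can no longer act as a nucleophile. Its coupling with 3 (1.5 equiv, TMSOTf or BF3·OEt2, CH2Cl2) should give the iodo dimer diol F3, already carrying the C6 handle. Benzylation with NaH/BnBr brings F3 back to the route at 7, so the late iodination of step 6 is not needed.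

3. Step 10. Regio- or Z-selectivity may erode in the ruthenium-catalysed addition of the bulky acid, and any E isomer would pass into the C2/C3 relative configuration. The fallback sets out from 11 and fixes the geometry before the C–O bond is made. Dibromo-olefination with CBr4/PPh3 should give the 1,1-dibromoalkene F4. Hydrogenolysis of the bromine trans to the aryl group with Bu3SnH and Pd(PPh3)4 should give the (Z)-β-bromostyrene F5. Ullmann-type substitution with CuO2CCMe3 (monovalent copper pivalate) in pyridine, which retains alkene geometry, comes back to the route at 13.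

Further compounds

F1 | step 11 | tribromo dodeca-O-benzyl trimer triol, [8-bromo-tetra-O-benzylepicatechin]-(4β→6)-[8-bromo-tetra-O-benzylepicatechin]-(4β→6)-[8-bromo-tetra-O-benzylepicatechin] | c1c(OCc3ccccc3)c(Br)c2c(c1OCc3ccccc3)[C@H](c8c(OCc3ccccc3)c(Br)c9c(c8OCc3ccccc3)[C@H](c5c(OCc3ccccc3)c(Br)c6c(c5OCc3ccccc3)C[C@@H](O)[C@@H](c7ccc(OCc3ccccc3)c(OCc3ccccc3)c7)O6)[C@@H](O)[C@@H](c4ccc(OCc3ccccc3)c(OCc3ccccc3)c4)O9)[C@@H](O)[C@@H](c4ccc(OCc3ccccc3)c(OCc3ccccc3)c4)O2

F2 | step 4 | 8-bromo-6-iodo-4β-(2-ethoxyethoxy)-5,7,3′,4′-tetra-O-benzylepicatechin | Ic1c(OCc3ccccc3)c(Br)c2c(c1OCc3ccccc3)[C@H](OCCOCC)[C@@H](O)[C@@H](c4ccc(OCc3ccccc3)c(OCc3ccccc3)c4)O2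

F3 | step 4 | iodo dimer diol, [8-bromo-6-iodo-tetra-O-benzylepicatechin]-(4β→6)-[8-bromo-tetra-O-benzylepicatechin] | Ic1c(OCc3ccccc3)c(Br)c2c(c1OCc3ccccc3)[C@H](c5c(OCc3ccccc3)c(Br)c6c(c5OCc3ccccc3)C[C@@H](O)[C@@H](c7ccc(OCc3ccccc3)c(OCc3ccccc3)c7)O6)[C@@H](O)[C@@H](c4ccc(OCc3ccccc3)c(OCc3ccccc3)c4)O2

F4 | step 10 | 4-(2,2-dibromoethenyl)-1,2-bis(benzyloxy)benzene | BrC(Br)=Cc1ccc(OCc2ccccc2)c(OCc2ccccc2)c1

F5 | step 10 | (Z)-4-(2-bromoethenyl)-1,2-bis(benzyloxy)benzene | Br/C=C\c1ccc(OCc2ccccc2)c(OCc2ccccc2)c1
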